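**Plan**

- Numbering follows 1,4-naphthoquinone: C1 and C4 are the carbonyls, the side chain sits on C2 (carbinol carbon C1'), and the hydroxyls are on C5 and C8. The ring C4a–C5–C6–C7–C8–C8a has para OH groups at C5/C8 and neighbouring CH groups at C6/C7. It is therefore read as a 1,4-dioxygenated cyclohexa-1,3-diene (C5–C6–C7–C8) laid across the C4a–C8a edge of a benzoquinone whose other alkene already carries the side chain. A CH2–CH2 bridge once joining C5 and C8 accounts for the aromatic oxidation level.
- Retrosynthetic cuts, in order: the two O–Si bonds; the C5/C8 ethano bridge (restored); C4a–C5 and C8a–C8 ([4+2]); quinone back to a 1,4-dimethoxybenzene; the ester C(=O)–O bond; the C3'=C4' alkene (metathesis); C1'–C2' (allylation).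
- Forward: the chain is built on 2,5-dimethoxybenzaldehyde (allyl, then prenyl by metathesis, then ester) and the arene is oxidised to the benzoquinone (ring C1–C4). The Diels–Alder reaction then closes the second ring as a bicyclo[2.2.2]octene, which is dehydrogenated, loses ethylene and is desilylated.
- Stereochemistry: the only stereocentre, C1' (R), is set by reagent-controlled allylboration with the borane derived from (−)-α-pinene and is never a reacting centre afterwards. The four centres created in the cycloaddition are transient.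

Key step: step 7

Assumption 1: the naphthazarin is written as the tautomer with the side chain on the quinoid ring; the tautomers equilibrate rapidly, so no step has to distinguish them.
Assumption 2: the facial sense of step 1 is taken by analogy with benzaldehyde, for which the (+)-α-pinene-derived allylborane is known to give the (S)-carbinol; the antipodal reagent is therefore used for the (R)-carbinol.

**Route**

Step 1
Reactants: 1 2,5-dimethoxybenzaldehyde
Product: 3 (R)-1-(2,5-dimethoxyphenyl)but-3-en-1-ol, via borinate ester 2 (not isolated)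
Conditions: (+)-Ipc2B(allyl) (1 M in pentane, 1.2 equiv), Et2O, −78 °C; then 3 M NaOH, 30% H2O2, 0 °C → rt
Reagents that add atoms: (+)-B-allyldiisopinocampheylborane [from (−)-α-pinene], C=CCB([C@H]1C[C@H]2C[C@@H]([C@@H]1C)C2(C)C)[C@H]1C[C@H]2C[C@@H]([C@@H]1C)C2(C)C
Why: Brown allylboration through a closed chair Zimmerman–Traxler transition state in which the isopinocampheyl groups from (−)-α-pinene direct allyl to the Re face of the aryl aldehyde, so C1' should be set as (R) under reagent control, and the oxidative work-up cleaves the borinate without touching arene or alkene.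

Step 2
Reactants: 3 (R)-1-(2,5-dimethoxyphenyl)but-3-en-1-ol; 4 2-methyl-2-butene
Product: 5 (R)-1-(2,5-dimethoxyphenyl)-4-methylpent-3-en-1-ol
Conditions: Grubbs II (5 mol%), 2-methyl-2-butene (large excess, co-solvent), CH2Cl2, 40 °C, sealed vessel
Reagents that add atoms: none
Why: Olefin cross-metathesis of a terminal alkene with excess 2-methyl-2-butene exchanges =CH2 for =CMe2 with release of propene; free homoallylic alcohols are tolerated and the carbinol centre is remote from the reacting alkene.

Step 3
Reactants: 6 3-hydroxy-3-methylbutanoic acid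
Product: 8 3-acetoxy-3-methylbutanoic acid, via mixed anhydride 7 (not isolated)
Conditions: AcCl (neat, 4 equiv), 0 °C → rt; evaporate; THF/H2O, rt
Reagents that add atoms: acetyl chloride, CC(=O)Cl
Why: Acetylation of a tertiary alcohol with neat acetyl chloride also converts the carboxyl group into the mixed anhydride, which water cleaves at the less hindered acetyl carbonyl, and the absence of base disfavours loss of acetate to senecioic acid.

Step 4
Reactants: 5 (R)-1-(2,5-dimethoxyphenyl)-4-methylpent-3-en-1-ol; 8 3-acetoxy-3-methylbutanoic acid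
Product: 9 (R)-1-(2,5-dimethoxyphenyl)-4-methylpent-3-en-1-yl 3-acetoxy-3-methylbutanoate
Conditions: DCC (1.2 equiv), DMAP (10 mol%), CH2Cl2, 0 °C → rt
Reagents that add atoms: none
Why: Steglich esterification acylates the secondary benzylic alcohol via the acylpyridinium without breaking the C1'–O bond, so configuration is retained, and low temperature with only catalytic DMAP limits β-elimination of the tertiary acetate.

Step 5
Reactants: 9 (R)-1-(2,5-dimethoxyphenyl)-4-methylpent-3-en-1-yl 3-acetoxy-3-methylbutanoate
Product: 10 (R)-1-(3,6-dioxocyclohexa-1,4-dien-1-yl)-4-methylpent-3-en-1-yl 3-acetoxy-3-methylbutanoate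
Conditions: CAN (2.5 equiv), MeCN/H2O (2:1), 0 °C, 15 min; used promptly
Reagents that add atoms: water, O
Why: Oxidative demethylation of a 1,4-dimethoxyarene by ceric ammonium nitrate (two one-electron oxidations, ipso attack of water, loss of methanol) is fast at 0 °C and is routinely compatible with prenyl-type alkenes and esters.

Step 6
Reactants: 11 1,4-cyclohexanedione
Product: 12 1,4-bis(trimethylsilyloxy)cyclohexa-1,3-diene
Conditions: TMSCl (2.5 equiv), Et3N (3 equiv), DMF, 80 °C; pentane extraction, distillation
Reagents that add atoms: chlorotrimethylsilane, C[Si](C)(C)Cl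
Why: Thermodynamic double silyl enol ether formation should favour the conjugated 1,3-diene, and any unconjugated double-bond isomer carried along is inert toward dienophiles and leaves with the excess diene after step 7.

Step 7
Reactants: 10 (R)-1-(3,6-dioxocyclohexa-1,4-dien-1-yl)-4-methylpent-3-en-1-yl 3-acetoxy-3-methylbutanoate; 12 1,4-bis(trimethylsilyloxy)cyclohexa-1,3-diene
Product: 13 2-substituted 5,8-bis(trimethylsilyloxy)-5,8-ethano-4a,5,8,8a-tetrahydronaphthalene-1,4-dione (cis-fused; mixture at the four new centres; C1' = R)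
Conditions: 12 (1.5 equiv), PhMe, rt, Ar, dark
Reagents that add atoms: none
Why: A concerted, suprafacial [4+2] cycloaddition of normal electron demand joins the s-cis-locked, doubly donor-substituted diene 12 to the unsubstituted CH=CH alkene of quinone 10, forming C4a–C5 and C8a–C8 in one event; the closest known reaction type is the Diels–Alder addition of benzoquinones to 1-silyloxy- and 1,4-dioxygenated cyclohexa-1,3-dienes used ahead of Alder–Rickert aromatisation. The one new ring (C4a–C5–C6–C7–C8–C8a) closes by intermolecular [4+2] annulation, and because the diene is cyclic it arises inside a bicyclo[2.2.2]octene whose saturated bridge is the future ethylene. Four stereocentres appear (C4a, C8a and the two bridgeheads): the cis ring fusion follows from suprafacial addition and the bridgeheads are fixed by the bicycle, while endo/exo and the face relative to C1' are uncontrolled and need not be, since all four centres become sp2 in steps 8 and 9. The selectivity needed is site selectivity between the two quinone alkenes: the future C2=C3 bond carries the branched side chain, which shields it and, as an alkyl donor, makes it the poorer dienophile, so addition should occur at the unsubstituted alkene; the symmetric diene removes any regiochemical question and the electron-rich prenyl alkene is not a dienophile for it. Aprotic, acid-free conditions at room temperature should keep the silyl enol ethers, the tertiary acetate and the (R) centre untouched.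

Step 8
Reactants: 13 Diels–Alder adduct
Product: 15 2-substituted 5,8-bis(trimethylsilyloxy)-5,8-ethano-5,8-dihydronaphthalene-1,4-dione (bridged quinone), via bridged hydroquinone 14 (not isolated)
Conditions: Ag2O (3 equiv), Et3N (5 mol%), MgSO4, CH2Cl2, 0 °C → rt, dark
Reagents that add atoms: none
Why: Base-catalysed double enolisation of the cis-fused ene-dione, driven by aromatisation, gives hydroquinone 14, which Ag2O oxidises at once to the quinone so that the free hydroquinone has no time to expel the benzylic carboxylate; β-elimination of the silyloxy groups is excluded because it would require a bridgehead alkene.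

Step 9
Reactants: 15 bridged quinone
Product: 17 (R)-1-(5,8-dihydroxy-1,4-dioxo-1,4-dihydronaphthalen-2-yl)-4-methylpent-3-en-1-yl 3-acetoxy-3-methylbutanoate (the target), via bis(trimethylsilyl) naphthoquinone 16 (not isolated)
Conditions: PhMe, 110 °C, Ar stream; then 1 M HCl, THF, 0 °C
Reagents that add atoms: none
Why: In an Alder–Rickert cycloreversion the bicyclo[2.2.2]octa-2,5-diene should lose its saturated bridge as ethylene, driven by aromatisation and gas loss, turning the silyloxy bridgeheads into aromatic C5 and C8; cold dilute acid then hydrolyses the aryl trimethylsilyl ethers while leaving the tertiary acetate, the benzylic ester and the alkene alone.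

**Compound list**

1 | 2,5-dimethoxybenzaldehyde | COc1ccc(OC)c(C=O)c1 | starting material
2 | (R)-1-(2,5-dimethoxyphenyl)but-3-en-1-yl diisopinocampheylborinate | C=CC[C@@H](OB([C@H]1C[C@H]2C[C@@H]([C@@H]1C)C2(C)C)[C@H]1C[C@H]2C[C@@H]([C@@H]1C)C2(C)C)c1cc(OC)ccc1OC | intermediate (not isolated)
3 | (R)-1-(2,5-dimethoxyphenyl)but-3-en-1-ol | O[C@H](CC=C)c1cc(OC)ccc1OC | intermediate
4 | 2-methyl-2-butene | CC=C(C)C | starting material
5 | (R)-1-(2,5-dimethoxyphenyl)-4-methylpent-3-en-1-ol | O[C@H](CC=C(C)C)c1cc(OC)ccc1OC | intermediate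
6 | 3-hydroxy-3-methylbutanoic acid | CC(C)(O)CC(=O)O | starting material
7 | acetic 3-acetoxy-3-methylbutanoic anhydride | CC(=O)OC(C)(C)CC(=O)OC(C)=O | intermediate (not isolated)
8 | 3-acetoxy-3-methylbutanoic acid | CC(=O)OC(C)(C)CC(=O)O | intermediate
9 | (R)-1-(2,5-dimethoxyphenyl)-4-methylpent-3-en-1-yl 3-acetoxy-3-methylbutanoate | CC(=O)OC(C)(C)CC(=O)O[C@H](CC=C(C)C)c1cc(OC)ccc1OC | intermediate
10 | (R)-1-(3,6-dioxocyclohexa-1,4-dien-1-yl)-4-methylpent-3-en-1-yl 3-acetoxy-3-methylbutanoate | CC(=O)OC(C)(C)CC(=O)O[C@H](CC=C(C)C)C1=CC(=O)C=CC1=O | intermediate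
11 | 1,4-cyclohexanedione | O=C1CCC(=O)CC1 | starting material
12 | 1,4-bis(trimethylsilyloxy)cyclohexa-1,3-diene | C[Si](C)(C)OC1=CC=C(O[Si](C)(C)C)CC1 | intermediate
13 | Diels–Alder adduct: 2-[(R)-side chain]-5,8-bis(trimethylsilyloxy)-5,8-ethano-4a,5,8,8a-tetrahydronaphthalene-1,4-dione (ring-fusion and bridgehead centres left open) | CC(=O)OC(C)(C)CC(=O)O[C@H](CC=C(C)C)C1=CC(=O)C2C(C1=O)C1(O[Si](C)(C)C)C=CC2(O[Si](C)(C)C)CC1 | intermediate
14 | bridged hydroquinone: 2-[(R)-side chain]-5,8-bis(trimethylsilyloxy)-5,8-ethano-5,8-dihydronaphthalene-1,4-diol (bridgeheads left open) | CC(=O)OC(C)(C)CC(=O)O[C@H](CC=C(C)C)c1cc(O)c2c(c1O)C1(O[Si](C)(C)C)C=CC2(O[Si](C)(C)C)CC1 | intermediate (not isolated)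
15 | bridged quinone: 2-[(R)-side chain]-5,8-bis(trimethylsilyloxy)-5,8-ethano-5,8-dihydronaphthalene-1,4-dione (bridgeheads left open) | CC(=O)OC(C)(C)CC(=O)O[C@H](CC=C(C)C)C1=CC(=O)C2=C(C1=O)C1(O[Si](C)(C)C)C=CC2(O[Si](C)(C)C)CC1 | intermediate
16 | (R)-1-[1,4-dioxo-5,8-bis(trimethylsilyloxy)-1,4-dihydronaphthalen-2-yl]-4-methylpent-3-en-1-yl 3-acetoxy-3-methylbutanoate | CC(=O)OC(C)(C)CC(=O)O[C@H](CC=C(C)C)C1=CC(=O)c2c(O[Si](C)(C)C)ccc(O[Si](C)(C)C)c2C1=O | intermediate (not isolated)
17 | (R)-1-(5,8-dihydroxy-1,4-dioxo-1,4-dihydronaphthalen-2-yl)-4-methylpent-3-en-1-yl 3-acetoxy-3-methylbutanoate | CC(=O)OC(C)(C)CC(=O)O[C@H](CC=C(C)C)C1=CC(=O)c2c(O)ccc(O)c2C1=O | target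

**Step count and risks**

Total steps: 9. Longest linear sequence: 7 (steps 1, 2, 4, 5, 7, 8, 9); steps 3 and 6 are side branches.

Steps most likely to fail:

Step 9. The retro-[4+2] may need a temperature at which the side chain suffers first, for example by acid-catalysed loss of acetic acid from the tertiary acetate once traces of acid appear, or by ene-type cyclisation of the prenyl alkene onto the quinone. The fallback sets out from quinone 10 and uses an oxygen-bridged diene, so that neither oxidation nor extrusion is needed. 2,5-Bis(trimethylsilyloxy)furan F1 (from succinic anhydride, TMSCl, Et3N, cat. ZnCl2) should add at or below room temperature across the same unsubstituted alkene of 10 to give the 7-oxabicyclo[2.2.1]heptene adduct F2. On work-up with dilute acid the bridging ketal should collapse with loss of the two silyl groups to the 4a,8a-dihydronaphthalene-1,4,5,8-tetraone F3, the keto tautomer of the naphthazarin, which enolises to 17. The same C4a–C5 and C8a–C8 bonds are formed and the route is rejoined at 17.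

Step 8. The transient hydroquinone may expel the benzylic carboxylate through an ortho-quinone methide, or the amine may erode C1' of the product quinone through its quinone-methide tautomer. The fallback sets out from adduct 13 and traps the double enol as it forms. TMSCl/Et3N (CH2Cl2, 0 °C) should give the aromatic tetrakis(trimethylsilyl) ether F4, in which neither a free phenol nor a quinone is exposed to base. Thermolysis (xylene, 140 °C) should extrude ethylene to the 1,4,5,8-tetrakis(trimethylsilyloxy)naphthalene F5. Brief treatment with aqueous CAN (MeCN/H2O, 0 °C) should oxidise the more electron-rich, alkylated ring to 16, where the route is rejoined and the acid hydrolysis of step 9 completes the synthesis.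

Step 7. Trimethylsilyl groups may be lost from the dienol ether (hydrolysis, silyl transfer to the quinone, Mukaiyama–Michael addition in place of cycloaddition) or from the adduct, whose free β-hydroxy ketone would then open by retro-aldol cleavage. The fallback sets out from 11 and 10 and uses sturdier silyl groups with a fluoride end-game. TBSOTf/Et3N (CH2Cl2, 0 °C) should convert 11 into 1,4-bis(tert-butyldimethylsilyloxy)cyclohexa-1,3-diene F6. Cycloaddition to 10 (PhMe, 60 °C) should give the bis-TBS adduct F7. Ag2O with a trace of Et3N should lead through the bis-TBS bridged hydroquinone F8 to the bis-TBS bridged quinone F9. Heating in toluene should give the 5,8-bis(tert-butyldimethylsilyloxy)naphthoquinone F10, and HF·pyridine (THF, 0 °C) should free the phenols, rejoining the route at 17.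

**Further compounds**

F1 | step 9 | 2,5-bis(trimethylsilyloxy)furan | C[Si](C)(C)Oc1ccc(O[Si](C)(C)C)o1
F2 | step 9 | oxa-bridged adduct: 2-[(R)-side chain]-5,8-bis(trimethylsilyloxy)-5,8-epoxy-4a,5,8,8a-tetrahydronaphthalene-1,4-dione | CC(=O)OC(C)(C)CC(=O)O[C@H](CC=C(C)C)C1=CC(=O)C2C(C1=O)C1(O[Si](C)(C)C)C=CC2(O[Si](C)(C)C)O1
F3 | step 9 | 2-[(R)-side chain]-4a,8a-dihydronaphthalene-1,4,5,8-tetraone | CC(=O)OC(C)(C)CC(=O)O[C@H](CC=C(C)C)C1=CC(=O)C2C(C1=O)C(=O)C=CC2=O
F4 | step 8 | 2-[(R)-side chain]-1,4,5,8-tetrakis(trimethylsilyloxy)-5,8-ethano-5,8-dihydronaphthalene | CC(=O)OC(C)(C)CC(=O)O[C@H](CC=C(C)C)c1cc(O[Si](C)(C)C)c2c(c1O[Si](C)(C)C)C1(O[Si](C)(C)C)C=CC2(O[Si](C)(C)C)CC1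
F5 | step 8 | 2-[(R)-side chain]-1,4,5,8-tetrakis(trimethylsilyloxy)naphthalene | CC(=O)OC(C)(C)CC(=O)O[C@H](CC=C(C)C)c1cc(O[Si](C)(C)C)c2c(O[Si](C)(C)C)ccc(O[Si](C)(C)C)c2c1O[Si](C)(C)C
F6 | step 7 | 1,4-bis(tert-butyldimethylsilyloxy)cyclohexa-1,3-diene | CC(C)(C)[Si](C)(C)OC1=CC=C(O[Si](C)(C)C(C)(C)C)CC1
F7 | step 7 | bis-TBS Diels–Alder adduct | CC(=O)OC(C)(C)CC(=O)O[C@H](CC=C(C)C)C1=CC(=O)C2C(C1=O)C1(O[Si](C)(C)C(C)(C)C)C=CC2(O[Si](C)(C)C(C)(C)C)CC1
F8 | step 7 | bis-TBS bridged hydroquinone | CC(=O)OC(C)(C)CC(=O)O[C@H](CC=C(C)C)c1cc(O)c2c(c1O)C1(O[Si](C)(C)C(C)(C)C)C=CC2(O[Si](C)(C)C(C)(C)C)CC1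
F9 | step 7 | bis-TBS bridged quinone | CC(=O)OC(C)(C)CC(=O)O[C@H](CC=C(C)C)C1=CC(=O)C2=C(C1=O)C1(O[Si](C)(C)C(C)(C)C)C=CC2(O[Si](C)(C)C(C)(C)C)CC1
F10 | step 7 | (R)-1-[5,8-bis(tert-butyldimethylsilyloxy)-1,4-dioxo-1,4-dihydronaphthalen-2-yl]-4-methylpent-3-en-1-yl 3-acetoxy-3-methylbutanoate | CC(=O)OC(C)(C)CC(=O)O[C@H](CC=C(C)C)C1=CC(=O)c2c(O[Si](C)(C)C(C)(C)C)ccc(O[Si](C)(C)C(C)(C)C)c2C1=O
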